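**Plan**

1. Atom labels follow the cyclopenta[c]pyridine skeleton of each alkaloid half (C1, N2, C3, C4, C4a, C5, C6, C7, C7a). The retrosynthesis first cuts the two ester C6–O bonds (Mitsunobu, inversion), giving an α-truxillic diacid (the head-to-tail [2+2] dimer of O-tosylferulic acid) and two molecules of the 6S amino alcohol, 6-epi-incarvilline.
2. In the amino alcohol, N–CH3 is traced to N–CO2CH3, the C4 methyl to a C4 ketone and the C6 oxygen to an exocyclic C6 methylene. This exposes the enabling feature: C5, C6 (oxygenated) and C7 (methyl-bearing) of the cyclopentane form a three-carbon bridge between C4a and C7a, the α- and β-carbons of a piperidine-ring enone, so C7–C7a and C5–C4a are cut as a methyl-trimethylenemethane (3+2).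
3. Forward: the piperidinone ring comes from furfurylamine by aza-Achmatowicz ring expansion, the cyclopentane is annulated onto it by the Pd–TMM cycloaddition, the cyclobutane is closed separately by solid-state photodimerisation, and two amino alcohol molecules are then esterified to the diacid.
4. Stereochemistry: C7a, C4a and C7 arise in the ligand-controlled cycloaddition (cis fusion enforced by the tether); C4 by convex-face hydrogenation; C6 by convex-face hydride delivery followed by Mitsunobu inversion; the cyclobutane by crystal packing.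
5. Any residual minor enantiomer of the amino alcohol ends up mainly in a separable heterochiral diester during the double esterification, which raises the enantiomeric purity of the target.

Key step: step 6

Assumption: the sense of asymmetric induction of the chiral Pd–TMM catalyst on enone 7 is not known in advance; the ligand antipode that gives (4aR,7S,7aS)-13 is to be identified in a first small-scale run and used throughout.

**Route**

Step 1
Reactants: 1 furfurylamine; 2 methyl chloroformate
Product: 3 methyl (furan-2-ylmethyl)carbamate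
Conditions: ClCO2Me, 2 M aq. NaOH, CH2Cl2, 0 °C
Reagents that add atoms: none
Why: Schotten–Baumann N-acylation of the primary amine gives the carbamate, which activates nitrogen for the ring expansion and whose carbonyl carbon later becomes the N-methyl group.

Step 2
Reactants: 3 methyl (furan-2-ylmethyl)carbamate
Product: 5 methyl 6-hydroxy-3-oxo-3,6-dihydropyridine-1(2H)-carboxylate (racemic), via Z-keto-enal 4 (not isolated)
Conditions: mCPBA, CH2Cl2, 0 °C → rt
Reagents that add atoms: meta-chloroperoxybenzoic acid, O=C(OO)c1cccc(Cl)c1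
Why: aza-Achmatowicz rearrangement: epoxidation of the furan at its substituted C=C bond and ring opening give the cis-enedione 4, whose carbamate N–H adds to the aldehyde and closes the six-membered hemiaminal.

Step 3
Reactants: 5 methyl 6-hydroxy-3-oxo-3,6-dihydropyridine-1(2H)-carboxylate
Product: 7 methyl 3-oxo-3,6-dihydropyridine-1(2H)-carboxylate, via N-acyliminium ion 6 (not isolated)
Conditions: Et3SiH, TFA, CH2Cl2, −40 → 0 °C
Reagents that add atoms: none
Why: acid ionises the hemiaminal to the N-acyliminium ion, which triethylsilane reduces at the carbon next to nitrogen (ionic hydrogenation of an N-acyliminium ion), leaving the conjugated enone intact.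

Step 4
Reactants: 8 (2-bromoprop-2-en-1-yl)trimethylsilane; 9 acetaldehyde
Product: 11 3-[(trimethylsilyl)methyl]but-3-en-2-ol (racemic), via vinyl Grignard reagent 10 (not isolated)
Conditions: Mg, THF, rt; MeCHO, −78 → 0 °C; pH 7 buffer
Reagents that add atoms: none
Why: magnesium insertion into the vinyl C–Br bond and 1,2-addition to acetaldehyde (Grignard reaction) build the methyl-bearing carbinol; the allylsilane tolerates base and a neutral quench, and the carbinol configuration is irrelevant because it is lost on ionisation in step 6.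

Step 5
Reactants: 11 3-[(trimethylsilyl)methyl]but-3-en-2-ol
Product: 12 3-[(trimethylsilyl)methyl]but-3-en-2-yl acetate (racemic)
Conditions: Ac2O, pyridine, DMAP (cat.), CH2Cl2, 0 °C → rt
Reagents that add atoms: acetic anhydride, CC(=O)OC(C)=O
Why: DMAP-catalysed acetylation of the secondary allylic alcohol installs the leaving group that Pd(0) ionises in step 6, under mildly basic conditions that avoid protodesilylation.

Step 6
Reactants: 7 methyl 3-oxo-3,6-dihydropyridine-1(2H)-carboxylate; 12 3-[(trimethylsilyl)methyl]but-3-en-2-yl acetate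
Product: 13 methyl (4aR,7S,7aS)-7-methyl-6-methylidene-4-oxooctahydro-2H-cyclopenta[c]pyridine-2-carboxylate
Conditions: Pd(dba)2 (5 mol %), BINOL-derived trans-2,5-bis(2-naphthyl)pyrrolidine phosphoramidite (10 mol %, antipode as in the assumption), PhMe, 0 → 23 °C
Reagents that add atoms: none
Why: Pd(0) ionises the allylic acetate and the released acetate removes the silyl group, giving the zwitterionic Pd–trimethylenemethane complex, which equilibrates so that its methyl-bearing terminus is the nucleophilic carbon; this carbon adds to the enone β-carbon C7a, and the enolate carbon C4a then attacks the cationic η3-allylpalladium terminus C5 and releases Pd(0). The closest known reaction type is the palladium-catalysed TMM (3+2) cycloaddition of silyl allylic acetates to cyclic enones, run enantioselectively with chiral phosphoramidite ligands. The cyclopentane is closed by enolate C-allylation at the proximal allyl terminus, formally a 5-endo-trig attack that is feasible because the electrophile is a Pd-bound allyl cation, and the short tether allows only the cis ring fusion, which fixes C4a relative to C7a. C7a is set by the ligand, which selects the enone face in the conjugate addition, and C7 is set in the same bond-forming event with the methyl turned away from the piperidinone ring (exo); this centre also becomes epimerisable towards that more stable orientation once C6 is a ketone. The step needs the methyl group next to C7a, which the preference of a substituted Pd–TMM to bond through its substituted terminus should secure, and 1,4- rather than 1,2-addition, which the soft carbon nucleophile and the absence of a Lewis-acid co-catalyst should secure.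

Step 7
Reactants: 13 methyl (4aR,7S,7aS)-7-methyl-6-methylidene-4-oxooctahydro-2H-cyclopenta[c]pyridine-2-carboxylate
Product: 14 methyl (4R,4aR,7S,7aS)-4-hydroxy-4,7-dimethyl-6-methylideneoctahydro-2H-cyclopenta[c]pyridine-2-carboxylate
Conditions: MeLi, CeCl3, THF, −78 °C
Reagents that add atoms: methyllithium, [Li]C
Why: the weakly basic organocerium reagent adds to the enolisable C4 ketone without deprotonating C4a or attacking the carbamate (organocerium 1,2-addition); convex-face attack should place the methyl exo and the hydroxyl endo, a centre that is re-set in step 9.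

Step 8
Reactants: 14 methyl (4R,4aR,7S,7aS)-4-hydroxy-4,7-dimethyl-6-methylideneoctahydro-2H-cyclopenta[c]pyridine-2-carboxylate
Product: 16 methyl (4R,4aR,7S,7aR)-4-hydroxy-4,7-dimethyl-6-oxooctahydro-2H-cyclopenta[c]pyridine-2-carboxylate, via spiro ozonide 15 (not isolated)
Conditions: O3, CH2Cl2, −78 °C; PPh3, −78 °C → rt
Reagents that add atoms: ozone, [O-][O+]=O
Why: ozonolysis of the only alkene (Criegee mechanism, secondary ozonide reduced by the phosphine) unmasks the C6 ketone while the carbamate and the tertiary alcohol are inert; C7, now α to the ketone, can be equilibrated with mild base to the exo-methyl epimer if step 6 left any of the other.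

Step 9
Reactants: 16 methyl (4R,4aR,7S,7aR)-4-hydroxy-4,7-dimethyl-6-oxooctahydro-2H-cyclopenta[c]pyridine-2-carboxylate
Product: 19 methyl (4R,4aS,7S,7aR)-4,7-dimethyl-6-oxooctahydro-2H-cyclopenta[c]pyridine-2-carboxylate, via exocyclic alkene 17 (not isolated), via enecarbamate 18 (not isolated)
Conditions: Burgess reagent, PhMe, 60 °C; aqueous wash, crude into EtOAc; H2 (3 atm), 10% Pd/C, rt
Reagents that add atoms: none
Why: the Burgess dehydration is a syn elimination, and with the C4 hydroxyl anti to C4a–H only the C3 and methyl hydrogens can be reached, so alkenes 17 and 18 should form but not the C4=C4a isomer; heterogeneous hydrogenation then adds hydrogen to both from the convex face, anti to the C4a–C5 bond, which sets C4 as R.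

Step 10
Reactants: 19 methyl (4R,4aS,7S,7aR)-4,7-dimethyl-6-oxooctahydro-2H-cyclopenta[c]pyridine-2-carboxylate
Product: 21 (4R,4aS,6S,7S,7aR)-2,4,7-trimethyloctahydro-1H-cyclopenta[c]pyridin-6-ol (6-epi-incarvilline), via hydroxy carbamate 20 (not isolated)
Conditions: LiAlH4, THF, −78 → 0 °C, then reflux; aq. NaOH work-up
Reagents that add atoms: none
Why: at low temperature the small hydride attacks the C6 ketone from the convex face (away from the piperidine ring and the endo C4 methyl, the trans-2-methylcyclopentanol outcome typical of LiAlH4) to give the 6S alkoxide, and on heating the methyl carbamate is reduced to N–CH3 (hydride reduction of a carbamate).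

Step 11
Reactants: 22 ferulic acid
Product: 23 (2E)-3-{3-methoxy-4-[(4-methylbenzenesulfonyl)oxy]phenyl}prop-2-enoic acid
Conditions: TsCl, aq. NaOH, THF, 0 °C → rt; then HCl
Reagents that add atoms: p-toluenesulfonyl chloride, Cc1ccc(cc1)S(=O)(=O)Cl
Why: the phenoxide is sulfonylated selectively (Schotten–Baumann sulfonylation), since any mixed anhydride at the carboxylate is hydrolysed in the aqueous base; the tosylate masks the phenol and gives a crystalline acid.

Step 12
Reactants: 23 (2E)-3-{3-methoxy-4-[(4-methylbenzenesulfonyl)oxy]phenyl}prop-2-enoic acid (two molecules)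
Product: 24 (1α,2α,3β,4β)-2,4-bis[3-methoxy-4-(tosyloxy)phenyl]cyclobutane-1,3-dicarboxylic acid
Conditions: hν (high-pressure Hg lamp, Pyrex), crystalline powder, rt
Reagents that add atoms: none
Why: topochemical [2+2] photocycloaddition: in head-to-tail (α-type) packing the alkenes of centrosymmetrically related molecules lie parallel and close, so irradiation of the solid should give only the centrosymmetric α-truxillic dimer and fix all four cyclobutane centres.

Step 13
Reactants: 21 (4R,4aS,6S,7S,7aR)-2,4,7-trimethyloctahydro-1H-cyclopenta[c]pyridin-6-ol (two equivalents); 24 (1α,2α,3β,4β)-2,4-bis[3-methoxy-4-(tosyloxy)phenyl]cyclobutane-1,3-dicarboxylic acid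
Product: 25 bis[(4R,4aS,6R,7S,7aR)-2,4,7-trimethyloctahydro-1H-cyclopenta[c]pyridin-6-yl] (1α,2α,3β,4β)-2,4-bis[3-methoxy-4-(tosyloxy)phenyl]cyclobutane-1,3-dicarboxylate
Conditions: PPh3, DIAD, THF, 0 °C → rt
Reagents that add atoms: none
Why: Mitsunobu esterification: each C6 hydroxyl is activated as its oxyphosphonium ion and displaced by a carboxylate of 24 with SN2 inversion (6S → 6R), while the tosylates keep the phenols from competing as nucleophiles.

Step 14
Reactants: 25 bis-tosylate diester
Product: 26 bis[(4R,4aS,6R,7S,7aR)-2,4,7-trimethyloctahydro-1H-cyclopenta[c]pyridin-6-yl] (1α,2α,3β,4β)-2,4-bis(4-hydroxy-3-methoxyphenyl)cyclobutane-1,3-dicarboxylate (incarvillateine)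
Conditions: 5% Na(Hg), Na2HPO4, MeOH, 0 °C; AcOH quench
Reagents that add atoms: none
Why: electron-transfer cleavage of the aryl sulfonate S–O bonds by sodium amalgam (reductive desulfonylation) frees both phenols; the phosphate buffer holds back methoxide so the two hindered esters should not be transesterified, and no stereocentre is touched.

**Compound list**

1 | furfurylamine | NCc1ccco1 | starting material
2 | methyl chloroformate | COC(=O)Cl | starting material
3 | methyl (furan-2-ylmethyl)carbamate | COC(=O)NCc1ccco1 | intermediate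
4 | methyl N-[(3Z)-2,5-dioxopent-3-en-1-yl]carbamate | COC(=O)NCC(=O)/C=C\C=O | intermediate (not isolated)
5 | methyl 6-hydroxy-3-oxo-3,6-dihydropyridine-1(2H)-carboxylate (racemic) | COC(=O)N1CC(=O)C=CC1O | intermediate
6 | 1-(methoxycarbonyl)-3-oxo-2,3-dihydropyridin-1-ium (N-acyliminium ion) | COC(=O)[N+]1=CC=CC(=O)C1 | intermediate (not isolated)
7 | methyl 3-oxo-3,6-dihydropyridine-1(2H)-carboxylate | COC(=O)N1CC=CC(=O)C1 | intermediate
8 | (2-bromoprop-2-en-1-yl)trimethylsilane | C[Si](C)(C)CC(Br)=C | starting material
9 | acetaldehyde | CC=O | starting material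
10 | bromo[3-(trimethylsilyl)prop-1-en-2-yl]magnesium | C[Si](C)(C)CC(=C)[Mg]Br | intermediate (not isolated)
11 | 3-[(trimethylsilyl)methyl]but-3-en-2-ol (racemic) | CC(O)C(=C)C[Si](C)(C)C | intermediate
12 | 3-[(trimethylsilyl)methyl]but-3-en-2-yl acetate (racemic) | CC(OC(C)=O)C(=C)C[Si](C)(C)C | intermediate
13 | methyl (4aR,7S,7aS)-7-methyl-6-methylidene-4-oxooctahydro-2H-cyclopenta[c]pyridine-2-carboxylate | C=C1C[C@@H]2[C@@H](CN(C(=O)OC)CC2=O)[C@@H]1C | intermediate
14 | methyl (4R,4aR,7S,7aS)-4-hydroxy-4,7-dimethyl-6-methylideneoctahydro-2H-cyclopenta[c]pyridine-2-carboxylate | C=C1C[C@@H]2[C@@H](CN(C(=O)OC)C[C@]2(C)O)[C@@H]1C | intermediate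
15 | methyl (4R,4aR,7S,7aR)-4-hydroxy-4,7-dimethyloctahydrospiro[cyclopenta[c]pyridine-6,3'-[1,2,4]trioxolane]-2-carboxylate (secondary ozonide, both configurations at the spiro carbon) | O1COOC12C[C@@H]3[C@@H](CN(C(=O)OC)C[C@]3(C)O)[C@@H]2C | intermediate (not isolated)
16 | methyl (4R,4aR,7S,7aR)-4-hydroxy-4,7-dimethyl-6-oxooctahydro-2H-cyclopenta[c]pyridine-2-carboxylate | O=C1C[C@@H]2[C@@H](CN(C(=O)OC)C[C@]2(C)O)[C@@H]1C | intermediate
17 | methyl (4aR,7S,7aR)-7-methyl-4-methylidene-6-oxooctahydro-2H-cyclopenta[c]pyridine-2-carboxylate | O=C1C[C@@H]2[C@@H](CN(C(=O)OC)CC2=C)[C@@H]1C | intermediate (not isolated)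
18 | methyl (4aR,7S,7aR)-4,7-dimethyl-6-oxo-1,4a,5,6,7,7a-hexahydro-2H-cyclopenta[c]pyridine-2-carboxylate | O=C1C[C@@H]2[C@@H](CN(C(=O)OC)C=C2C)[C@@H]1C | intermediate (not isolated)
19 | methyl (4R,4aS,7S,7aR)-4,7-dimethyl-6-oxooctahydro-2H-cyclopenta[c]pyridine-2-carboxylate | O=C1C[C@@H]2[C@@H](CN(C(=O)OC)C[C@@H]2C)[C@@H]1C | intermediate
20 | methyl (4R,4aS,6S,7S,7aR)-6-hydroxy-4,7-dimethyloctahydro-2H-cyclopenta[c]pyridine-2-carboxylate (as its aluminium alkoxide) | O[C@H]1C[C@@H]2[C@@H](CN(C(=O)OC)C[C@@H]2C)[C@@H]1C | intermediate (not isolated)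
21 | (4R,4aS,6S,7S,7aR)-2,4,7-trimethyloctahydro-1H-cyclopenta[c]pyridin-6-ol (6-epi-incarvilline) | O[C@H]1C[C@@H]2[C@@H](CN(C)C[C@@H]2C)[C@@H]1C | intermediate
22 | ferulic acid | COc1cc(/C=C/C(=O)O)ccc1O | starting material
23 | (2E)-3-{3-methoxy-4-[(4-methylbenzenesulfonyl)oxy]phenyl}prop-2-enoic acid | COc1cc(/C=C/C(=O)O)ccc1OS(=O)(=O)c1ccc(C)cc1 | intermediate
24 | (1α,2α,3β,4β)-2,4-bis[3-methoxy-4-(tosyloxy)phenyl]cyclobutane-1,3-dicarboxylic acid | COc1cc([C@H]2[C@H](C(=O)O)[C@H](c3ccc(OS(=O)(=O)c4ccc(C)cc4)c(OC)c3)[C@H]2C(=O)O)ccc1OS(=O)(=O)c1ccc(C)cc1 | intermediate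
25 | bis[(4R,4aS,6R,7S,7aR)-2,4,7-trimethyloctahydro-1H-cyclopenta[c]pyridin-6-yl] (1α,2α,3β,4β)-2,4-bis[3-methoxy-4-(tosyloxy)phenyl]cyclobutane-1,3-dicarboxylate | COc1cc([C@H]2[C@H](C(=O)O[C@@H]3C[C@@H]4[C@@H](CN(C)C[C@@H]4C)[C@@H]3C)[C@H](c3ccc(OS(=O)(=O)c4ccc(C)cc4)c(OC)c3)[C@H]2C(=O)O[C@@H]2C[C@@H]3[C@@H](CN(C)C[C@@H]3C)[C@@H]2C)ccc1OS(=O)(=O)c1ccc(C)cc1 | intermediate
26 | bis[(4R,4aS,6R,7S,7aR)-2,4,7-trimethyloctahydro-1H-cyclopenta[c]pyridin-6-yl] (1α,2α,3β,4β)-2,4-bis(4-hydroxy-3-methoxyphenyl)cyclobutane-1,3-dicarboxylate (incarvillateine) | COc1cc([C@H]2[C@H](C(=O)O[C@@H]3C[C@@H]4[C@@H](CN(C)C[C@@H]4C)[C@@H]3C)[C@H](c3ccc(O)c(OC)c3)[C@H]2C(=O)O[C@@H]2C[C@@H]3[C@@H](CN(C)C[C@@H]3C)[C@@H]2C)ccc1O | target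

**Step count**

Total: 14 steps. Longest linear sequence: 10 steps (1, 2, 3, 6, 7, 8, 9, 10, 13, 14, from furfurylamine).

**Steps most likely to fail**

Step 6. The process at risk is enantiofacial discrimination: the chiral Pd–TMM complex may not distinguish the two faces of this small cis-enone well enough, and a ligand-poor background pathway would erode selectivity further. The fallback replaces catalyst control by classical resolution. It sets out from 21 of whatever enantiomeric composition the sequence delivers, down to the racemate obtained when step 6 is run with triisopropyl phosphite as achiral ligand and steps 7–10 are kept unchanged. Compound 21 is combined with (2R,3R)-O,O'-dibenzoyltartaric acid in ethanol/acetone, and the 1:1 salt of 21 with (2R,3R)-2,3-bis(benzoyloxy)butanedioic acid F1 is separated from its diastereomer by fractional crystallisation. Aqueous NaOH and extraction then return to 21 in enantiopure form.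

Step 9. Two processes are at risk. The elimination may run towards the ring-fusion hydrogen, giving the tetrasubstituted C4=C4a alkene, which resists hydrogenation and erases C4a; this is likely if the methyl group in step 7 entered from the concave face. The hydrogenation may also select the face poorly. The fallback is a radical deoxygenation that forms no alkene. From 16, acylation with methyl chlorooxoacetate (DMAP, pyridine, CH2Cl2) gives the tertiary oxalate methyl (4R,4aR,7S,7aR)-4-[(methoxyoxalyl)oxy]-4,7-dimethyl-6-oxooctahydro-2H-cyclopenta[c]pyridine-2-carboxylate F2. Bu3SnH/AIBN in refluxing toluene cleaves its C4–O bond homolytically (Barton–McCombie-type deoxygenation), and the tertiary C4 radical should take hydrogen from the stannane on the convex face, which leads back to 19.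

Step 13. The processes at risk are elimination of the hindered C6 oxyphosphonium ion and stalling at the mono-ester, because the diacid is bulky and each alcohol carries a basic amine. The fallback separates inversion from ester formation. From 21, a Mitsunobu reaction with the small, more acidic 4-nitrobenzoic acid gives the inverted ester (4R,4aS,6R,7S,7aR)-2,4,7-trimethyloctahydro-1H-cyclopenta[c]pyridin-6-yl 4-nitrobenzoate F3. K2CO3 in methanol releases the 6R alcohol (4R,4aS,6R,7S,7aR)-2,4,7-trimethyloctahydro-1H-cyclopenta[c]pyridin-6-ol F4. Diacid 24 is converted with oxalyl chloride and catalytic DMF into (1α,2α,3β,4β)-2,4-bis[3-methoxy-4-(tosyloxy)phenyl]cyclobutane-1,3-dicarbonyl dichloride F5, which acylates two equivalents of F4 (pyridine, DMAP, CH2Cl2) with retention at C6 and returns to the route at 25.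

**Further compounds**

F1 | step 6 | 1:1 salt of 21 with (2R,3R)-2,3-bis(benzoyloxy)butanedioic acid | O[C@H]1C[C@@H]2[C@@H](CN(C)C[C@@H]2C)[C@@H]1C.OC(=O)[C@H](OC(=O)c1ccccc1)[C@@H](OC(=O)c1ccccc1)C(O)=O
F2 | step 9 | methyl (4R,4aR,7S,7aR)-4-[(methoxyoxalyl)oxy]-4,7-dimethyl-6-oxooctahydro-2H-cyclopenta[c]pyridine-2-carboxylate | O=C1C[C@@H]2[C@@H](CN(C(=O)OC)C[C@]2(C)OC(=O)C(=O)OC)[C@@H]1C
F3 | step 13 | (4R,4aS,6R,7S,7aR)-2,4,7-trimethyloctahydro-1H-cyclopenta[c]pyridin-6-yl 4-nitrobenzoate | O=C(O[C@@H]1C[C@@H]2[C@@H](CN(C)C[C@@H]2C)[C@@H]1C)c1ccc(cc1)[N+](=O)[O-]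
F4 | step 13 | (4R,4aS,6R,7S,7aR)-2,4,7-trimethyloctahydro-1H-cyclopenta[c]pyridin-6-ol | O[C@@H]1C[C@@H]2[C@@H](CN(C)C[C@@H]2C)[C@@H]1C
F5 | step 13 | (1α,2α,3β,4β)-2,4-bis[3-methoxy-4-(tosyloxy)phenyl]cyclobutane-1,3-dicarbonyl dichloride | COc1cc([C@H]2[C@H](C(=O)Cl)[C@H](c3ccc(OS(=O)(=O)c4ccc(C)cc4)c(OC)c3)[C@H]2C(=O)Cl)ccc1OS(=O)(=O)c1ccc(C)cc1
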